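The numbers in the tables come from a simulation from invented constants.

Start with the easy step: in the teal flask the starting material falls from 27.9% at 10.0 h to 0% at 60.0 h, so the last teal reading shows none of it left to turn over.

the same everywhere: starting material 0.10 M; temperature 25 °C

|  | partner | protic impurity | remark | time |
|---|---|---|---|---|
| teal | 1.5 equiv | 0.10 M | the very flask that is asked about, followed so far |  |
| red | 1.5 equiv | 0.20 M | run made earlier |  |
| flask | 1.50 equiv | 0.100 M |  | 3.0 d |

- teal (time / h: target / %, starting material / %): 10.0: 28.5, 27.9; 20.0: 52.5, 7.9; 30.0: 63.5, 2.8; 40.0: 69.8, 1.1; 50.0: 72.4, 0.1; 60.0: 73.6, 0
- red (time / h: target / %, starting material / %): 1.00: 0.6, 88.9; 2.00: 2.6, 78.3; 3.00: 4.4, 68.8; 4.00: 7.2, 60.1; 5.00: 10.7, 53.2; 6.00: 14.2, 46.7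

(readings scatter by 0.5 percentage points)

- gamma: at 3.0 d raise the temperature by 25 K, then wait 20 h
- zeta: change nothing and wait 20 h more
- beta: at 3.0 d take out 90% of the target then present, then wait 20 h
- eta: at 3.0 d add partner, 50.0% of the amount charged, then wait 20 h

- target that was removed still counts
- additions bring no volume worth counting

* target, in percent of the starting material first charged, at 3.0 d
* the option that brings most further target ("none" if no option brings more than 2 percentage points) (gamma / zeta / beta / eta / none)
* target present, with what was taken out counted in, in percent of the starting material first charged, after gamma
* target present, with what was taken out counted in, in percent of the starting material first charged, after beta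

Now the odd pair of numbers. The teal flask was charged with 1.5 equiv of partner, an excess over the starting material, yet its target reading is levelling off at 73.6%. Each gain in the last teal readings is roughly the same fraction of the one before, so you can estimate what is still to come by summing:

shrink per interval = 0.462

plateau = last reading + last gain × shrink / (1 − shrink) = 74.6%

room = everything charged − plateau = 25 percentage points

So by this estimate, read off scattered teal readings, this much material has left the starting material without becoming target. Take the plain one-to-one case as the zero of the scale, where each partner makes one target:

target per partner = plateau / equivalents of partner = 0.498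

This partner yield, target at the plateau per partner charged, puts half of the teal partner in target, as an estimate. The readings can't prove where the rest went. I reckon that it was lost, which makes partner the limiting reagent in effect, despite its excess. Then eta is the option to choose:

gain from eta = partner yield × partner added = 37 points

That is more than the room, so the room caps the gain, and 20 h may deliver part of it. I put the target now at 74.6%. I expect beta to stay near that value, and gamma too, though no run shows a temperature change.

The forecast, which parts from my reckoning on the best option, says 74.4%, beta as best, 65% after gamma and 86% after beta: “The fit I + partner ⇌ target works well”.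

The flask gives 75.5% at 3.0 d. The best option is eta, which adds 14 points and reaches 89.9%, while gamma ends at 76.0% and beta at 76.4%.

    partner → second intermediate (k = 0.0380 min⁻¹, Ea = 86.0 kJ mol⁻¹)
    open intermediate + second intermediate → target (k = 0.0150 M⁻¹ min⁻¹, Ea = 56.0 kJ mol⁻¹)
    partner + protic impurity → quenched reagent (k = 0.0350 M⁻¹ min⁻¹, Ea = 74.0 kJ mol⁻¹)
    second intermediate → side product (k = 4.00 × 10⁻⁴ min⁻¹, Ea = 106 kJ mol⁻¹)
    starting material → open intermediate (k = 0.00210 min⁻¹, Ea = 92.0 kJ mol⁻¹)
    (constants at 25 °C)

In this flask at 72.0 h, partner stands at 0% and second intermediate at 0.00326 M, and that intermediate goes into target at 0.92 of the rate at which it goes into side product. Side product stands at 0.0593 M beside 75.5% target in this flask, and its target per partner charged, the partner yield taken at that time, reads 0.503. The neighbour charged with 0.060 M of starting material has a partner yield of 0.433 at the same time, with target at 64.9% and open intermediate at 35.1% of its own charge after 72.0 h.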